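**Plan**
- Retrosynthesis: the two acetates and the O7–prenyl bond are cut last. Ring A is then opened at C8–C8a and C4a–C5, which leaves a 2-aryl-3-acetoxy-5-bromo-4-pyranone and a four-carbon bis-silyl dienol ether of methyl 4-methoxyacetoacetate.
- Enabling feature: ring A carries oxygen at C5 and C7 (1,3-related) and methoxy at C8. That is the 4-methoxyacetoacetate pattern fused onto the C4a–C8a edge of a 4-pyranone, and a bromine on the future C4a supplies the oxidation level of the arene.
- The pyranone goes back to a 3-bromofuryl carbinol (ring expansion, then hydrolysis of the C4 bromide) and so to 3-bromofuran and O-silyl vanillin.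
- Forward order: ring B comes with vanillin, ring C is made from the furan, ring A is annulated onto ring C, then O7 is prenylated and the acetates are removed.
- Stereochemistry: the target has no stereocentre and no configured double bond. Racemic and diastereomeric intermediates converge because every sp3 centre is destroyed on aromatisation.

Key step: step 9

Remark on the chemistry: the silyl enol ethers 14–16 are expected as E/Z mixtures; one isomer is drawn, and the geometry is lost when ring A aromatises.

**Step 1**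
Reactants: 1 vanillin
Product: 2 4-(tert-butyldimethylsilyloxy)-3-methoxybenzaldehyde
Conditions: tBuMe2SiCl, imidazole, DMF, 20 °C
Reagents that add atoms: tert-butyldimethylsilyl chloride, CC(C)(C)[Si](C)(C)Cl
Why: Imidazole-promoted O-silylation of a phenol removes the acidic proton before the organolithium step and gives an ether that aqueous acid cleaves later.

**Step 2**
Reactants: 3 3-bromofuran; 2 4-(tert-butyldimethylsilyloxy)-3-methoxybenzaldehyde
Product: 5 (3-bromofuran-2-yl)[4-(tert-butyldimethylsilyloxy)-3-methoxyphenyl]methanol, via 3-bromo-2-furyllithium 4 (not isolated)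
Conditions: LiN(iPr)2, THF, −78 °C; then 2, −78 → −40 °C; aq. NH4Cl
Reagents that add atoms: none
Why: Directed α-lithiation, in which LiN(iPr)2 removes the C2 proton between the ring oxygen and the bromine without bromine–lithium exchange, is followed by 1,2-addition to the aldehyde; the carbinol centre is racemic and disappears in step 4.

**Step 3**
Reactants: 5 (3-bromofuran-2-yl)[4-(tert-butyldimethylsilyloxy)-3-methoxyphenyl]methanol
Product: 7 4-bromo-2-[4-(tert-butyldimethylsilyloxy)-3-methoxyphenyl]-6-hydroxy-2H-pyran-3(6H)-one, via bromo hydroxy oxo enal 6 (not isolated)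
Conditions: mCPBA, CH2Cl2, 0 °C
Reagents that add atoms: 3-chloroperbenzoic acid (mCPBA), OOC(=O)c1cccc(Cl)c1
Why: In this Achmatowicz oxidative ring expansion the peracid oxidises the furan, which is far more nucleophilic than the aryl silyl ether, to the cis-enedione 6, and 6 closes to the hemiacetal with the bromine at C4 (anomers and the racemic C2 centre are carried as a mixture).

**Step 4**
Reactants: 7 4-bromo-2-[4-(tert-butyldimethylsilyloxy)-3-methoxyphenyl]-6-hydroxy-2H-pyran-3(6H)-one
Product: 9 3-hydroxy-2-(4-hydroxy-3-methoxyphenyl)-4H-pyran-4-one, via silyl-protected hydroxypyranone 8 (not isolated)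
Conditions: 2 M HCl, 1,4-dioxane, 80 °C
Reagents that add atoms: water, O
Why: This is the second stage of the halogen-based maltol synthesis, in which hot aqueous acid enolises the benzylic C2, removes water and replaces the C4 bromide by oxygen to give the aromatic 3-hydroxy-4-pyranone, and the same acid hydrolyses the phenolic silyl ether.

**Step 5**
Reactants: 9 3-hydroxy-2-(4-hydroxy-3-methoxyphenyl)-4H-pyran-4-one
Product: 10 3-acetoxy-2-(4-acetoxy-3-methoxyphenyl)-4H-pyran-4-one
Conditions: Ac2O, pyridine, DMAP (cat.), CH2Cl2, 20 °C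
Reagents that add atoms: acetic anhydride, CC(=O)OC(C)=O
Why: DMAP-catalysed acylation caps the enolic 3-OH and the phenol as acetates, which deactivate the aryl ring toward bromine, tolerate silyl triflate and are removed at the end by methanolysis.

**Step 6**
Reactants: 10 3-acetoxy-2-(4-acetoxy-3-methoxyphenyl)-4H-pyran-4-one
Product: 12 3-acetoxy-2-(4-acetoxy-3-methoxyphenyl)-5-bromo-4H-pyran-4-one, via trans-5,6-dibromide 11 (not isolated)
Conditions: Br2 (1.05 equiv), CH2Cl2, −10 °C; then Et3N, 0 °C
Reagents that add atoms: bromine, BrBr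
Why: Bromine addition–dehydrobromination, as used for 3-bromochromones, should place bromine at C5 because Br2 adds to the unhindered enol-ether-like C5=C6 bond and Et3N removes the acidic C5 proton with loss of the C6 bromide, while the aryl ring bearing acetoxy and pyranonyl groups reacts more slowly.

**Step 7**
Reactants: 13 methyl 4-methoxyacetoacetate
Product: 14 methyl 4-methoxy-3-(trimethylsilyloxy)but-2-enoate
Conditions: Me3SiCl, Et3N, toluene, 20 °C
Reagents that add atoms: chlorotrimethylsilane, C[Si](C)(C)Cl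
Why: Soft enolisation and O-silylation of a β-keto ester is the standard first stage of a 1,3-bis(silyloxy)diene synthesis.

**Step 8**
Reactants: 14 methyl 4-methoxy-3-(trimethylsilyloxy)but-2-enoate
Product: 16 (1Z,3Z)-1,4-dimethoxy-1,3-bis(trimethylsilyloxy)buta-1,3-diene, via lithium dienolate 15 (not isolated)
Conditions: LiN(iPr)2, THF, −78 °C; Me3SiCl, −78 → 20 °C; non-aqueous work-up
Reagents that add atoms: chlorotrimethylsilane, C[Si](C)(C)Cl
Why: γ-Deprotonation at the CH2(OMe) carbon and O-silylation of the dienolate (Chan-type diene synthesis) give the moisture-sensitive diene, which is used directly.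

**Step 9**
Reactants: 12 3-acetoxy-2-(4-acetoxy-3-methoxyphenyl)-5-bromo-4H-pyran-4-one; 16 (1Z,3Z)-1,4-dimethoxy-1,3-bis(trimethylsilyloxy)buta-1,3-diene
Product: 21 3-acetoxy-2-(4-acetoxy-3-methoxyphenyl)-5,7-dihydroxy-8-methoxychromen-4-one, via silyloxypyrylium triflate 17 (not isolated), via Michael adduct 18 (not isolated), via bromo ketal cycloadduct 19 (not isolated), via bis-silyl ether 20 (not isolated)
Conditions: Me3SiOTf (2.2 equiv), CH2Cl2, 20 °C; then 16 (1.5 equiv), −78 → 20 °C; Et3N (4 equiv), 0 → 20 °C; 1 M HCl, THF, 20 °C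
Reagents that add atoms: none
Why: Proposed new method: Me3SiOTf converts pyranone 12 into the 4-silyloxypyrylium salt 17, whose unsubstituted C6 accepts the nucleophilic CH(OMe) terminus of 16 (vinylogous Mukaiyama–Michael addition, C8–C8a) to give 18, and the bromo silyl enol ether carbon C5 of 18 then adds to the ester carbon once this is O-silylated to a dialkoxycarbenium ion (Mukaiyama–Claisen-type closure, C4a–C5), giving ketal 19. Et3N with the remaining silyl triflate enolises ring A, so that the now doubly allylic tertiary bromide leaves with the C8a hydrogen and MeOSiMe3 leaves from the C5 ketal to give arene 20, which the acid work-up desilylates to 21. The closest known reactions are the Brassard-type benzannulation of halo-quinones by 1-alkoxy-1-silyloxydienes and the silyl-triflate-mediated additions and twofold Michael annulations of siloxydienes on 4-silyloxybenzopyrylium ions generated from chromones. Ring A closes by a stepwise ionic [4+2] annulation whose second bond forms in a six-membered exo-trig closure, and the four sp3 centres of 19 are erased on aromatisation, so no stereocentre has to be controlled. The step needs attack at C6 and not at C2, which the 2-aryl and 3-acetoxy substituents secure by hindrance and by donation into C2, and it needs the diene to bond first through its CH(OMe) terminus, which its polarity dictates. The bromine at C4a secures the rest: it leaves no acidic hydrogen for β-elimination of the ring oxygen, which is the usual fate of such adducts, and it supplies the oxidation level for aromatisation, so that 21 emerges with the 5-OH chelated and the 7-OH free.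

**Step 10**
Reactants: 21 3-acetoxy-2-(4-acetoxy-3-methoxyphenyl)-5,7-dihydroxy-8-methoxychromen-4-one; 22 prenyl bromide
Product: 23 3-acetoxy-2-(4-acetoxy-3-methoxyphenyl)-5-hydroxy-8-methoxy-7-(3-methylbut-2-enyloxy)chromen-4-one
Conditions: 22 (1.1 equiv), K2CO3 (1.2 equiv), acetone, 20 °C
Reagents that add atoms: none
Why: In this Williamson etherification carbonate deprotonates only the acidic, non-chelated 7-OH para to the carbonyl, while the 5-OH stays hydrogen-bonded to C4=O, so the allylic bromide should alkylate O7 selectively.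

**Step 11**
Reactants: 23 3-acetoxy-2-(4-acetoxy-3-methoxyphenyl)-5-hydroxy-8-methoxy-7-(3-methylbut-2-enyloxy)chromen-4-one
Product: 24 3,5-dihydroxy-2-(4-hydroxy-3-methoxyphenyl)-8-methoxy-7-(3-methylbut-2-enyloxy)chromen-4-one
Conditions: K2CO3 (2.5 equiv), MeOH, 0 → 20 °C, argon; then 1 M HCl
Reagents that add atoms: none
Why: Base-mediated transesterification cleaves the enol and aryl acetates at or below room temperature without touching the prenyl or methyl ethers, and exclusion of air protects the flavonol anion from oxidation.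

**Compound list**
1 | vanillin | COc1cc(C=O)ccc1O | starting material
2 | 4-(tert-butyldimethylsilyloxy)-3-methoxybenzaldehyde | COc1cc(C=O)ccc1O[Si](C)(C)C(C)(C)C | intermediate
3 | 3-bromofuran | Brc1ccoc1 | starting material
4 | 3-bromo-2-furyllithium (formed in situ) | [Li]c1occc1Br | intermediate
5 | (3-bromofuran-2-yl)[4-(tert-butyldimethylsilyloxy)-3-methoxyphenyl]methanol (racemic) | COc1cc(C(O)c2occc2Br)ccc1O[Si](C)(C)C(C)(C)C | intermediate
6 | (E)-3-bromo-5-[4-(tert-butyldimethylsilyloxy)-3-methoxyphenyl]-5-hydroxy-4-oxopent-2-enal (racemic, formed in situ) | O=C/C=C(Br)\C(=O)C(O)c1ccc(O[Si](C)(C)C(C)(C)C)c(OC)c1 | intermediate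
7 | 4-bromo-2-[4-(tert-butyldimethylsilyloxy)-3-methoxyphenyl]-6-hydroxy-2H-pyran-3(6H)-one (mixture of diastereomers) | COc1cc(C2OC(O)C=C(Br)C2=O)ccc1O[Si](C)(C)C(C)(C)C | intermediate
8 | 2-[4-(tert-butyldimethylsilyloxy)-3-methoxyphenyl]-3-hydroxy-4H-pyran-4-one (formed in situ) | COc1cc(-c2occc(=O)c2O)ccc1O[Si](C)(C)C(C)(C)C | intermediate
9 | 3-hydroxy-2-(4-hydroxy-3-methoxyphenyl)-4H-pyran-4-one | COc1cc(-c2occc(=O)c2O)ccc1O | intermediate
10 | 3-acetoxy-2-(4-acetoxy-3-methoxyphenyl)-4H-pyran-4-one | CC(=O)Oc1c(-c2ccc(OC(C)=O)c(OC)c2)occc1=O | intermediate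
11 | trans-3-acetoxy-2-(4-acetoxy-3-methoxyphenyl)-5,6-dibromo-5,6-dihydro-4H-pyran-4-one (racemic, one enantiomer drawn, formed in situ) | CC(=O)OC1=C(c2ccc(OC(C)=O)c(OC)c2)O[C@H](Br)[C@@H](Br)C1=O | intermediate
12 | 3-acetoxy-2-(4-acetoxy-3-methoxyphenyl)-5-bromo-4H-pyran-4-one | CC(=O)Oc1c(-c2ccc(OC(C)=O)c(OC)c2)occ(Br)c1=O | intermediate
13 | methyl 4-methoxyacetoacetate | COCC(=O)CC(=O)OC | starting material
14 | methyl 4-methoxy-3-(trimethylsilyloxy)but-2-enoate (E/Z mixture, Z drawn) | COC/C(O[Si](C)(C)C)=C/C(=O)OC | intermediate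
15 | lithium 1,4-dimethoxy-3-(trimethylsilyloxy)buta-1,3-dien-1-olate (formed in situ) | CO/C=C(O[Si](C)(C)C)/C=C(/OC)O[Li] | intermediate
16 | (1Z,3Z)-1,4-dimethoxy-1,3-bis(trimethylsilyloxy)buta-1,3-diene | CO/C=C(O[Si](C)(C)C)/C=C(/OC)O[Si](C)(C)C | intermediate
17 | 3-acetoxy-2-(4-acetoxy-3-methoxyphenyl)-5-bromo-4-(trimethylsilyloxy)pyrylium trifluoromethanesulfonate (formed in situ) | CC(=O)Oc1c(-c2ccc(OC(C)=O)c(OC)c2)[o+]cc(Br)c1O[Si](C)(C)C.[O-]S(=O)(=O)C(F)(F)F | intermediate
18 | methyl 4-[5-acetoxy-6-(4-acetoxy-3-methoxyphenyl)-3-bromo-4-(trimethylsilyloxy)-2H-pyran-2-yl]-4-methoxy-3-(trimethylsilyloxy)but-2-enoate (stereoisomer mixture, formed in situ) | COC(=O)C=C(O[Si](C)(C)C)C(OC)C1OC(-c2ccc(OC(C)=O)c(OC)c2)=C(OC(C)=O)C(O[Si](C)(C)C)=C1Br | intermediate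
19 | 3-acetoxy-2-(4-acetoxy-3-methoxyphenyl)-4a-bromo-5,8-dimethoxy-5,7-bis(trimethylsilyloxy)-4a,5,8,8a-tetrahydro-4H-chromen-4-one (stereoisomer mixture, formed in situ) | COC1C(O[Si](C)(C)C)=CC(OC)(O[Si](C)(C)C)C2(Br)C(=O)C(OC(C)=O)=C(c3ccc(OC(C)=O)c(OC)c3)OC12 | intermediate
20 | 3-acetoxy-2-(4-acetoxy-3-methoxyphenyl)-8-methoxy-5,7-bis(trimethylsilyloxy)chromen-4-one (formed in situ) | COc1cc(-c2oc3c(OC)c(O[Si](C)(C)C)cc(O[Si](C)(C)C)c3c(=O)c2OC(C)=O)ccc1OC(C)=O | intermediate
21 | 3-acetoxy-2-(4-acetoxy-3-methoxyphenyl)-5,7-dihydroxy-8-methoxychromen-4-one | COc1cc(-c2oc3c(OC)c(O)cc(O)c3c(=O)c2OC(C)=O)ccc1OC(C)=O | intermediate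
22 | prenyl bromide (1-bromo-3-methylbut-2-ene) | CC(C)=CCBr | starting material
23 | 3-acetoxy-2-(4-acetoxy-3-methoxyphenyl)-5-hydroxy-8-methoxy-7-(3-methylbut-2-enyloxy)chromen-4-one | COc1cc(-c2oc3c(OC)c(OCC=C(C)C)cc(O)c3c(=O)c2OC(C)=O)ccc1OC(C)=O | intermediate
24 | 3,5-dihydroxy-2-(4-hydroxy-3-methoxyphenyl)-8-methoxy-7-(3-methylbut-2-enyloxy)chromen-4-one | COc1cc(-c2oc3c(OC)c(OCC=C(C)C)cc(O)c3c(=O)c2O)ccc1O | target

**Step count**
Total: 11 steps. Longest linear sequence: 9 steps (steps 1–6 and 9–11); steps 7–8 make the diene in parallel.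

**Steps most likely to fail**

1. Step 9 (ring A annulation). The ionic annulation may stall after the first carbon–carbon bond, because closure of the hindered bromo silyl enol ether onto the silylated ester is slow. Ring C may also open by β-elimination of its oxygen before hydrogen bromide is lost.
Fallback (chalcone route, known chemistry), from vanillin 1 back to 21: O-benzylation (BnBr, K2CO3, DMF) should give 4-(benzyloxy)-3-methoxybenzaldehyde F1. Claisen–Schmidt condensation of F1 with catalogued 2'-hydroxy-3',4',6'-trimethoxyacetophenone (KOH, EtOH) should give the chalcone (E)-3-[4-(benzyloxy)-3-methoxyphenyl]-1-(2-hydroxy-3,4,6-trimethoxyphenyl)prop-2-en-1-one F2. Algar–Flynn–Oyamada oxidation (H2O2, NaOH, MeOH) should give 2-[4-(benzyloxy)-3-methoxyphenyl]-3-hydroxy-5,7,8-trimethoxychromen-4-one F3. HBr in AcOH should then remove the benzyl ether and the two methyl ethers conjugated with the carbonyl (O5 and O7), while the 8- and 3'-methoxy groups are expected to survive, giving limocitrin F4. Ac2O (3 equiv) in pyridine should acetylate O3, O7 and O4' but not the chelated 5-OH, giving 3,7-diacetoxy-2-(4-acetoxy-3-methoxyphenyl)-5-hydroxy-8-methoxychromen-4-one F5. PhSH and imidazole in N-methylpyrrolidone should remove the 7-acetate selectively and deliver 21.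

2. Step 6 (C5 bromination). Electrophilic substitution on the methoxy-bearing aryl ring, or addition across the C2=C3 enol acetate, may compete with addition to C5=C6 and give mixtures of bromides.
Fallback (bromine brought in with the furan), from 2 back to 12: 3,4-dibromofuran is deprotonated with LiN(iPr)2 (THF, −78 °C) to 3,4-dibromo-2-furyllithium F6, which should add to 2 to give (3,4-dibromofuran-2-yl)[4-(tert-butyldimethylsilyloxy)-3-methoxyphenyl]methanol F7. Peracid ring expansion through (Z)-2,3-dibromo-5-[4-(tert-butyldimethylsilyloxy)-3-methoxyphenyl]-5-hydroxy-4-oxopent-2-enal F8 should give 4,5-dibromo-2-[4-(tert-butyldimethylsilyloxy)-3-methoxyphenyl]-6-hydroxy-2H-pyran-3(6H)-one F9. Aqueous CF3CO2H at 60 °C should exchange only the C4 bromide for oxygen and remove the silyl group, giving 5-bromo-3-hydroxy-2-(4-hydroxy-3-methoxyphenyl)-4H-pyran-4-one F10. Diacetylation under the conditions of step 5 then gives 12. This fallback also bypasses steps 2–5.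

3. Step 10 (O7 prenylation). Under carbonate, acetyl groups may migrate from O3 or O4' to the 7-phenoxide or be lost, which would give mixtures of prenyl ethers.
Fallback (Mitsunobu etherification), from 21 directly to 23: 3-methylbut-2-en-1-ol, PPh3 and diisopropyl azodicarboxylate in THF at 0 °C should alkylate the more acidic 7-OH under neutral conditions, with no free phenoxide and no new intermediate.

**Further compounds**
F1 | step 9 | 4-(benzyloxy)-3-methoxybenzaldehyde | COc1cc(C=O)ccc1OCc1ccccc1
F2 | step 9 | (E)-3-[4-(benzyloxy)-3-methoxyphenyl]-1-(2-hydroxy-3,4,6-trimethoxyphenyl)prop-2-en-1-one | COc1cc(/C=C/C(=O)c2c(O)c(OC)c(OC)cc2OC)ccc1OCc1ccccc1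
F3 | step 9 | 2-[4-(benzyloxy)-3-methoxyphenyl]-3-hydroxy-5,7,8-trimethoxychromen-4-one | COc1cc(-c2oc3c(OC)c(OC)cc(OC)c3c(=O)c2O)ccc1OCc1ccccc1
F4 | step 9 | 3,5,7-trihydroxy-2-(4-hydroxy-3-methoxyphenyl)-8-methoxychromen-4-one (limocitrin) | COc1cc(-c2oc3c(OC)c(O)cc(O)c3c(=O)c2O)ccc1O
F5 | step 9 | 3,7-diacetoxy-2-(4-acetoxy-3-methoxyphenyl)-5-hydroxy-8-methoxychromen-4-one | COc1cc(-c2oc3c(OC)c(OC(C)=O)cc(O)c3c(=O)c2OC(C)=O)ccc1OC(C)=O
F6 | step 6 | 3,4-dibromo-2-furyllithium | [Li]c1occ(Br)c1Br
F7 | step 6 | (3,4-dibromofuran-2-yl)[4-(tert-butyldimethylsilyloxy)-3-methoxyphenyl]methanol (racemic) | COc1cc(C(O)c2occ(Br)c2Br)ccc1O[Si](C)(C)C(C)(C)C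
F8 | step 6 | (Z)-2,3-dibromo-5-[4-(tert-butyldimethylsilyloxy)-3-methoxyphenyl]-5-hydroxy-4-oxopent-2-enal (racemic) | O=C/C(Br)=C(Br)\C(=O)C(O)c1ccc(O[Si](C)(C)C(C)(C)C)c(OC)c1
F9 | step 6 | 4,5-dibromo-2-[4-(tert-butyldimethylsilyloxy)-3-methoxyphenyl]-6-hydroxy-2H-pyran-3(6H)-one (mixture of diastereomers) | COc1cc(C2OC(O)C(Br)=C(Br)C2=O)ccc1O[Si](C)(C)C(C)(C)C
F10 | step 6 | 5-bromo-3-hydroxy-2-(4-hydroxy-3-methoxyphenyl)-4H-pyran-4-one | COc1cc(-c2occ(Br)c(=O)c2O)ccc1O
F0 | step 10 | none | none
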